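**Retrosynthetic overview**
- The strategy rests on ring A (C4a, C5, C6, C7, C8, C8a), a fully substituted benzene. Its four adjacent oxygen-bearing carbons C5–C8 are taken from the four ring carbons of dimethyl squarate, and C4a/C8a are the enol-ether carbons of a 2-aryl dihydropyran that already holds O1, C2, C3 and C4.
- Late disconnections: the C4 ketone goes back to a C4 carbinol (kept as a silyl ether during the annulation), and the C5 and C8 methyl ethers go back to a 5,8-hydroquinone.
- Ring A is opened to a 4-hydroxycyclobutenone by reversing a thermal ring expansion (C4a–C5 bond). That adduct is cut into a 6-lithiated dihydropyran and dimethyl squarate (C8–C8a bond).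
- Ring C is cut into 4-methoxybenzaldehyde and Danishefsky diene by an enantioselective hetero-Diels–Alder reaction, which sets C2.
- Order of ring formation: ring B is bought, ring C is made in step 1, ring A is made last in step 5.

Key step: step 5

Assumption: the (S)-BINOL–Ti(OiPr)4 catalyst is taken to attack the aldehyde face that leads to the 2S pyranone, by analogy with the facial preference of this catalyst family in other aldehyde additions; the sense is checked on the first batch (chiral HPLC, sign of rotation) and the ligand antipode is exchanged if it proves opposite.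

**Step 1**
Reactants: 1 4-methoxybenzaldehyde; 2 Danishefsky diene, (E)-1-methoxy-3-(trimethylsilyloxy)buta-1,3-diene
Product: 4 (S)-2-(4-methoxyphenyl)-2,3-dihydro-4H-pyran-4-one, via silylated aldol adduct 3 (not isolated)
Conditions: Ti(OiPr)4 (10 mol%), (S)-BINOL (20 mol%), 4 Å MS, Et2O, −20 °C; then CF3CO2H, CH2Cl2, 0 °C
Reagents that add atoms: none
Why: A Lewis-acid-catalysed Mukaiyama aldol addition of the silyl enol ether terminus of 2 to 1, followed by acid-induced oxa-Michael closure and loss of methanol (the stepwise form of the hetero-Diels–Alder reaction), should give the dihydropyranone, the BINOL–titanium complex shielding one face of the bound aldehyde so that C2 is formed in the S configuration.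

**Step 2**
Reactants: 4 (S)-2-(4-methoxyphenyl)-2,3-dihydro-4H-pyran-4-one
Product: 5 (2S,4S)-2-(4-methoxyphenyl)-3,4-dihydro-2H-pyran-4-ol (aryl and hydroxyl cis)
Conditions: NaBH4, CeCl3·7H2O, MeOH, −78 → −20 °C; work-up with a trace of Et3N
Reagents that add atoms: none
Why: In this Luche 1,2-reduction hydride should attack the cerium-activated carbonyl along the axial trajectory of the half-chair whose anisyl group is pseudo-equatorial, giving the pseudo-equatorial 4S alcohol cis to the aryl group and leaving the enol ether intact.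

**Step 3**
Reactants: 5 (2S,4S)-2-(4-methoxyphenyl)-3,4-dihydro-2H-pyran-4-ol
Product: 6 (2S,4S)-2-(4-methoxyphenyl)-4-(triisopropylsilyloxy)-3,4-dihydro-2H-pyran
Conditions: TIPSOTf, 2,6-lutidine, CH2Cl2, −78 → 0 °C
Reagents that add atoms: triisopropylsilyl triflate, CC(C)[Si](OS(=O)(=O)C(F)(F)F)(C(C)C)C(C)C
Why: Silylation of the secondary allylic alcohol with a silyl triflate and a hindered pyridine base is cold and buffered enough to avoid Ferrier-type ionization, and the triisopropylsilyl group is chosen because it resists attack and α-silyl deprotonation by t-BuLi in the next step.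

**Step 4**
Reactants: 6 (2S,4S)-2-(4-methoxyphenyl)-4-(triisopropylsilyloxy)-3,4-dihydro-2H-pyran; 7 dimethyl squarate (3,4-dimethoxycyclobut-3-ene-1,2-dione)
Product: 9 4-hydroxy-2,3-dimethoxy-4-[(4S,6S)-6-(4-methoxyphenyl)-4-(triisopropylsilyloxy)-5,6-dihydro-4H-pyran-2-yl]cyclobut-2-en-1-one (carbinol carbon as a mixture of epimers), via 6-lithio dihydropyran 8 (not isolated)
Conditions: t-BuLi (pentane), THF, −78 → 0 °C; then cannulated into 7 (excess), THF, −78 °C; NH4Cl (aq), −78 °C; chromatography on Et3N-deactivated silica
Reagents that add atoms: none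
Why: Kinetic vinylic deprotonation of the cyclic enol ether at its oxygen-bearing sp2 carbon (as practised on silylated glycals) should give the α-alkoxyvinyllithium 8, which adds 1,2 to one of the two equivalent carbonyl groups of the squarate at low temperature; the new carbinol centre forms as a mixture that step 5 erases.

**Step 5**
Reactants: 9 4-hydroxy-2,3-dimethoxy-4-[(4S,6S)-6-(4-methoxyphenyl)-4-(triisopropylsilyloxy)-5,6-dihydro-4H-pyran-2-yl]cyclobut-2-en-1-one
Product: 12 (2S,4S)-6,7-dimethoxy-2-(4-methoxyphenyl)-4-(triisopropylsilyloxy)chromane-5,8-diol, via dienylketene 10 (not isolated), via cyclohexadienone 11 (not isolated)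
Conditions: degassed toluene (0.01 M), reflux, Ar; concentrated under Ar and used at once
Reagents that add atoms: none
Why: Heating should trigger conrotatory 4π electrocyclic opening of the cyclobutenone to the dienylketene 10, the donor hydroxyl turning outward so that the dihydropyranyl group ends up cis to the ketene; this is the thermal ring expansion of 4-alkenyl-4-hydroxycyclobutenones (Moore rearrangement), known for squarate adducts of lithiated cyclic enol ethers. Ring A is then closed by a thermal 6π electrocyclization of the ketene C=C, the central C=C and the pyran C5=C6 bond, which forms the C4a–C5 bond (flavanone numbering) and gives the cyclohexa-2,4-dienone 11. Enolization of 11 with loss of the C4a hydrogen aromatizes ring A to the 5,8-hydroquinone and removes both temporary stereocentres (the carbinol carbon of 9 and C4a of 11), so no new stereocentre persists and C2 and C4 are spectators. The selectivity needed is torquoselectivity in the ring opening, secured by the strong preference of an oxygen donor on the sp3 carbon for outward rotation; the opposite rotation would put the hydroxyl next to the ketene and lead to a furanone. Oxygen is excluded and the solution is kept dilute so that the electron-rich hydroquinone neither oxidizes nor couples.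

**Step 6**
Reactants: 12 (2S,4S)-6,7-dimethoxy-2-(4-methoxyphenyl)-4-(triisopropylsilyloxy)chromane-5,8-diol
Product: 13 (2S,4S)-5,6,7,8-tetramethoxy-2-(4-methoxyphenyl)-4-(triisopropylsilyloxy)chromane
Conditions: MeI (excess), K2CO3, degassed DMF, Ar, rt → 40 °C
Reagents that add atoms: iodomethane, CI
Why: Williamson O-methylation of both phenols should be straightforward because C4 is still a silyl ether, so neither phenol is chelated to a carbonyl group, and exclusion of oxygen keeps the hydroquinone dianion from going to the quinone.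

**Step 7**
Reactants: 13 (2S,4S)-5,6,7,8-tetramethoxy-2-(4-methoxyphenyl)-4-(triisopropylsilyloxy)chromane
Product: 14 (2S,4S)-5,6,7,8-tetramethoxy-2-(4-methoxyphenyl)chroman-4-ol
Conditions: TBAF, THF, 0 °C → rt; aqueous work-up
Reagents that add atoms: none
Why: Fluoride-induced cleavage of the silyl ether (Si–F bond formation) should free the benzylic alcohol without acid, which matters because the electron-rich 4-chromanol would ionize under protic desilylation.

**Step 8**
Reactants: 14 (2S,4S)-5,6,7,8-tetramethoxy-2-(4-methoxyphenyl)chroman-4-ol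
Product: 15 (2S)-5,6,7,8-tetramethoxy-2-(4-methoxyphenyl)chroman-4-one [(2S)-5,6,7,8,4'-pentamethoxyflavanone]
Conditions: Dess–Martin periodinane, pyridine, CH2Cl2, 0 °C → rt
Reagents that add atoms: none
Why: Dess–Martin oxidation of the secondary benzylic alcohol to the aryl ketone runs under near-neutral buffered conditions, so the C2 stereocentre, which could be lost by base-induced retro-oxa-Michael opening to the chalcone, should be retained while the temporary C4 stereocentre is removed.

**Compound list**
1 | 4-methoxybenzaldehyde | COc1ccc(C=O)cc1 | starting material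
2 | Danishefsky diene, (E)-1-methoxy-3-(trimethylsilyloxy)buta-1,3-diene | CO/C=C/C(=C)O[Si](C)(C)C | starting material
3 | (S,E)-1-methoxy-5-(4-methoxyphenyl)-5-(trimethylsilyloxy)pent-1-en-3-one (formed in situ) | COc1ccc([C@H](CC(=O)/C=C/OC)O[Si](C)(C)C)cc1 | intermediate
4 | (S)-2-(4-methoxyphenyl)-2,3-dihydro-4H-pyran-4-one | COc1ccc([C@@H]2CC(=O)C=CO2)cc1 | intermediate
5 | (2S,4S)-2-(4-methoxyphenyl)-3,4-dihydro-2H-pyran-4-ol | COc1ccc([C@@H]2C[C@H](O)C=CO2)cc1 | intermediate
6 | (2S,4S)-2-(4-methoxyphenyl)-4-(triisopropylsilyloxy)-3,4-dihydro-2H-pyran | COc1ccc([C@@H]2C[C@H](O[Si](C(C)C)(C(C)C)C(C)C)C=CO2)cc1 | intermediate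
7 | dimethyl squarate (3,4-dimethoxycyclobut-3-ene-1,2-dione) | COC1=C(OC)C(=O)C1=O | starting material
8 | (2S,4S)-6-lithio-2-(4-methoxyphenyl)-4-(triisopropylsilyloxy)-3,4-dihydro-2H-pyran (formed in situ) | COc1ccc([C@@H]2C[C@H](O[Si](C(C)C)(C(C)C)C(C)C)C=C([Li])O2)cc1 | intermediate
9 | 4-hydroxy-2,3-dimethoxy-4-[(4S,6S)-6-(4-methoxyphenyl)-4-(triisopropylsilyloxy)-5,6-dihydro-4H-pyran-2-yl]cyclobut-2-en-1-one (carbinol carbon unassigned) | COc1ccc([C@@H]2C[C@H](O[Si](C(C)C)(C(C)C)C(C)C)C=C(C3(O)C(OC)=C(OC)C3=O)O2)cc1 | intermediate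
10 | (Z)-4-hydroxy-2,3-dimethoxy-4-[(4S,6S)-6-(4-methoxyphenyl)-4-(triisopropylsilyloxy)-5,6-dihydro-4H-pyran-2-yl]buta-1,3-dien-1-one, the dienylketene with the pyranyl group cis to the ketene-bearing carbon (formed in situ) | COc1ccc([C@@H]2C[C@H](O[Si](C(C)C)(C(C)C)C(C)C)C=C(/C(O)=C(OC)\C(OC)=C=O)O2)cc1 | intermediate
11 | (2S,4S)-8-hydroxy-6,7-dimethoxy-2-(4-methoxyphenyl)-4-(triisopropylsilyloxy)-2,3,4,4a-tetrahydro-5H-chromen-5-one, C4a undefined (formed in situ) | COc1ccc([C@@H]2C[C@H](O[Si](C(C)C)(C(C)C)C(C)C)C3C(=O)C(OC)=C(OC)C(O)=C3O2)cc1 | intermediate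
12 | (2S,4S)-6,7-dimethoxy-2-(4-methoxyphenyl)-4-(triisopropylsilyloxy)chromane-5,8-diol | COc1ccc([C@@H]2C[C@H](O[Si](C(C)C)(C(C)C)C(C)C)c3c(O)c(OC)c(OC)c(O)c3O2)cc1 | intermediate
13 | (2S,4S)-5,6,7,8-tetramethoxy-2-(4-methoxyphenyl)-4-(triisopropylsilyloxy)chromane | COc1ccc([C@@H]2C[C@H](O[Si](C(C)C)(C(C)C)C(C)C)c3c(OC)c(OC)c(OC)c(OC)c3O2)cc1 | intermediate
14 | (2S,4S)-5,6,7,8-tetramethoxy-2-(4-methoxyphenyl)chroman-4-ol | COc1ccc([C@@H]2C[C@H](O)c3c(OC)c(OC)c(OC)c(OC)c3O2)cc1 | intermediate
15 | (2S)-5,6,7,8,4'-pentamethoxyflavanone | COc1ccc([C@@H]2CC(=O)c3c(OC)c(OC)c(OC)c(OC)c3O2)cc1 | target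

**Total step count:** 8
**Longest linear sequence:** 8 steps (1 → 15)

**Steps most likely to fail**

1. Step 4. Metalation may take place at the benzylic C2–H (activated by both the aryl group and the ring oxygen) or ortho to the aryl methoxy group instead of at the vinylic C6–H, and leftover alkyllithium or its solvent-derived fragments may add to the squarate. Any epimerization at C2 would show up as the trans diastereomer relative to the C4 silyloxy group, so it would not stay hidden. Fallback, setting out from 6: benzenesulfinic acid is added across the enol ether (CH2Cl2, rt) to give the anomeric sulfone, (4S,6S)-6-(4-methoxyphenyl)-2-(phenylsulfonyl)-4-(triisopropylsilyloxy)tetrahydropyran F1. With n-BuLi in THF at −78 °C only the far more acidic α-sulfonyl position is deprotonated, giving the lithiated sulfone F2. This is added to 7 at −78 °C and quenched with NH4Cl to give the sulfonyl carbinol adduct F3. Loss of benzenesulfinic acid (MgBr2·OEt2, Et3N, CH2Cl2) then re-forms the C5=C6 enol ether, and the route is rejoined at 9.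

2. Step 5. The free hydroxyl may add to the ketene if the ring opening is not fully outward-selective (lactonization to a furanone), the hot hydroquinone may be oxidized by traces of air, and silanol may be lost from C4 next to the newly formed C5 phenol. Fallback, setting out from 9: the tertiary carbinol is methylated (MeI, Ag2O, K2CO3, MeCN, rt) to the 4-methoxycyclobutenone F4. Thermolysis in degassed toluene should then give, by the same electrocyclic cascade but without a hydroxyl that can trap the ketene, the monophenol (2S,4S)-6,7,8-trimethoxy-2-(4-methoxyphenyl)-4-(triisopropylsilyloxy)chroman-5-ol F5, which is not a hydroquinone and can be purified in air. A single O-methylation (MeI, K2CO3, DMF) brings the route back at 13.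

3. Step 6. Under base the hydroquinone dianion may be oxidized to the quinone by residual oxygen, and alkylation at the hindered C5 oxygen, peri to the bulky silyloxy group, may stall, giving mixtures. Fallback, setting out from 12: the crude hydroquinone is deliberately oxidized (Ag2O, Et2O, rt) to the stable quinone, (2S,4S)-6,7-dimethoxy-2-(4-methoxyphenyl)-4-(triisopropylsilyloxy)-3,4-dihydro-2H-chromene-5,8-dione F6, which is purified by chromatography. It is then reduced and methylated in one flask under reducing phase-transfer conditions (Na2S2O4, THF/H2O; then KOH, Me2SO4, Bu4NBr), returning to the route at 13.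

**Further compounds**
F1 | step 4 | (4S,6S)-6-(4-methoxyphenyl)-2-(phenylsulfonyl)-4-(triisopropylsilyloxy)tetrahydropyran (sulfonyl-bearing carbon as a mixture) | COc1ccc([C@@H]2C[C@H](O[Si](C(C)C)(C(C)C)C(C)C)CC(S(=O)(=O)c3ccccc3)O2)cc1
F2 | step 4 | 2-lithio derivative of sulfone F1 (formed in situ) | COc1ccc([C@@H]2C[C@H](O[Si](C(C)C)(C(C)C)C(C)C)CC([Li])(S(=O)(=O)c3ccccc3)O2)cc1
F3 | step 4 | 4-hydroxy-2,3-dimethoxy-4-[(4S,6S)-6-(4-methoxyphenyl)-2-(phenylsulfonyl)-4-(triisopropylsilyloxy)tetrahydropyran-2-yl]cyclobut-2-en-1-one (new centres as mixtures) | COc1ccc([C@@H]2C[C@H](O[Si](C(C)C)(C(C)C)C(C)C)CC(S(=O)(=O)c3ccccc3)(C3(O)C(OC)=C(OC)C3=O)O2)cc1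
F4 | step 5 | 2,3,4-trimethoxy-4-[(4S,6S)-6-(4-methoxyphenyl)-4-(triisopropylsilyloxy)-5,6-dihydro-4H-pyran-2-yl]cyclobut-2-en-1-one | COc1ccc([C@@H]2C[C@H](O[Si](C(C)C)(C(C)C)C(C)C)C=C(C3(OC)C(OC)=C(OC)C3=O)O2)cc1
F5 | step 5 | (2S,4S)-6,7,8-trimethoxy-2-(4-methoxyphenyl)-4-(triisopropylsilyloxy)chroman-5-ol | COc1ccc([C@@H]2C[C@H](O[Si](C(C)C)(C(C)C)C(C)C)c3c(O)c(OC)c(OC)c(OC)c3O2)cc1
F6 | step 6 | (2S,4S)-6,7-dimethoxy-2-(4-methoxyphenyl)-4-(triisopropylsilyloxy)-3,4-dihydro-2H-chromene-5,8-dione | COc1ccc([C@@H]2C[C@H](O[Si](C(C)C)(C(C)C)C(C)C)C3=C(O2)C(=O)C(OC)=C(OC)C3=O)cc1
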